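Remark on the chemistry: the target SMILES encodes the (2R,3S) meso diketone. Because nothing in a rhodium hydroacylation fixes the C2/C3 relationship, the hydroacylation product is carried as the meso/racemic mixture 11, and the pure meso compound 12 is numbered separately after an equilibration step.

## Structural features

The target is an open-chain butane-1,4-dione. C1 and C4 are aryl ketone carbons, each bonded to a 2,4-dihydroxyphenyl ring, and C2 and C3 each carry a 4-hydroxybenzyl group, so four separate benzene rings hang on a four-carbon chain and no ring has to be built. C2 and C3 are adjacent tertiary stereocentres with identical substituent sets; the configuration is (2R,3S), the achiral meso isomer, so only the relative configuration matters. Both stereocentres are α to a ketone and can epimerise, the 1,4-diketone closes to a furan under acid (Paal–Knorr), and the six phenols are oxidation-prone. Late steps therefore have to be neutral and reductive. The real difficulty is the C2–C3 region: two vicinal methines, each flanked by an aroyl and a benzyl group, have to be joined in the right relative configuration with no ring or auxiliary to relay stereochemistry. The molecule consists of two identical halves related through the midpoint of C2–C3, which invites a two-directional construction. Each half contains the unit ArC(=O)–CH–CH2Ar′, in which the carbonyl sits on a ring carbon whose neighbour C2′ bears a hydroxyl. This is the retron of a salicylaldehyde formyl C–H bond added across an aryl–CH=CH unit, and the C2′ hydroxyl that has to chelate rhodium is already part of the target.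

## Logic of the disconnections

13 to 12: the four O–H bonds of the para-hydroxyls (two on the benzyl rings, two on the resorcinol rings) are traced back to O–CH2Ph bonds. Benzyl ethers come off by neutral hydrogenolysis, so the last step exposes neither the α-stereocentres nor the 1,4-diketone to acid or base. The two ortho hydroxyls stay free because the key step needs them. The gain is a lipophilic, crystallisable intermediate. The demand is that hydrogenolysis leaves the aryl ketones alone.

12 to 11: no skeletal bond is cut; the C2–H and C3–H bonds are treated as exchangeable. The C–C bond-forming step cannot control the C2/C3 relationship, so the meso isomer is reached by enolisation with removal of the less soluble diastereomer. The gain is that the stereochemical problem is taken out of the key step. The demand is that epimerisation proceeds without oxidation or furan formation and that the meso form is the one that crystallises.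

11 to 8 and two molecules of 9, through 10: the C1–C2 and C4–C3 bonds (acyl carbon to methine) are cut together with the two benzylic C–H bonds. Each half is the adduct of a formyl C–H across an aryl–CH=CH unit, and the ortho hydroxyl of 9 is the chelating handle. The gain is large: a C58 diketone falls to a symmetric diene and a purchasable aldehyde, with both skeletal bonds made in one operation and no by-product. The demand is two successive additions with acyl on the internal carbons, and no migration of the remaining double bond of 10 before the second addition.

8 to 3 and 4, through 5, 6 and 7: both C=C bonds of the diene are cut, leaving a two-carbon dialdehyde at the centre and two benzylic phosphorus ylides. The gain is symmetry and cheap inputs. The demand is olefination at both ends of 4 and delivery of the E,E geometry, which is met by iodine equilibration of the isomer mixture.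

3 to 1 and 2: the benzylic C–P bond is cut. Both partners are commercial, and the forward step only requires a clean SN2 quaternisation.

## Other disconnections considered

Alternative 1: The cut is the C2–C3 bond, so the core is seen as two 4-oxygenated cinnamoyl units joined head to head. In the forward sense two 4-methoxycinnamoyl groups are esterified onto the peri-diol template A1 to give the bis-cinnamate A2. Its parallel double bonds should undergo [2+2] photocycloaddition to the template-bound cyclobutane diester A3, which has cis esters, cis aryl groups and a trans aryl/ester relationship. Reductive opening of the ring bond between the two aryl-bearing carbons and release from the template would give the meso diacid A4.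
- In favour: the template enforces the head-to-head, syn arrangement, so the cis ester relationship of A3 becomes the meso C2/C3 relationship under kinetic control. On stereocontrol this plan is the better one, since the chosen route relies on equilibration in step 4. The photodimerisation is also a well-understood reaction type and mechanistically more secure than step 3.
- Against: selective reductive cleavage of one doubly benzylic cyclobutane bond is not routine and would compete with cycloreversion and ester reduction. A4 is at the carboxylic acid level, so both aryl–C(=O) bonds still have to be made, in effect by the endgame of Alternative 2. The methyl ethers need a strongly Lewis-acidic deprotection that threatens the 1,4-diketone and the α-stereocentres.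
- Comparison: on structure it uses the same mirror symmetry as the chosen plan (equal). On mechanism its key step is safer but its ring opening is not. On step economy it would need roughly twice the five steps of the chosen route.

Alternative 2: The cut is at the two aryl–C(=O) bonds. In the forward sense at least two equivalents of the aryllithium A6 add to the meso bis(N-methoxy-N-methylamide) A5, and the chelated tetrahedral intermediates collapse on work-up to the hexakis(methoxymethyl) ether A7.
- In favour: ketone synthesis from N-methoxy-N-methylamides and aryllithiums is dependable known chemistry, so the key step is mechanistically more secure than step 3; this is a point on which it is the better plan. The C2/C3 configuration is defined before the key step. Both halves are installed at once, which equals the chosen plan in two-directional economy.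
- Against: A5 has to be assembled and purified as the meso isomer (dibenzylation of a succinate, diastereomer separation, amide formation), so the stereochemical problem is moved, not removed. The basic aryllithium can deprotonate the hindered α-CH of A5 instead of adding, which would erode the meso configuration. Six acetal protecting groups have to be removed from A7 with acid, the condition under which a 1,4-diketone cyclises to a furan. The route also needs low-temperature organolithium chemistry and a carcinogenic alkylating agent for the protections, so it is inferior on safety.
- Comparison: it would take about eight to nine steps against five, and the chosen route brings in the resorcinol ketone with its oxygen pattern complete and with full atom economy.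

Alternative 3: The cut is at two C–C bonds in each resorcinol ring, four in all, so the rings are built from an ynone and an oxygenated diene. In the forward sense the meso bis(ethynyl ketone) A8 would react twice with the diene A9. Each cycloadduct loses methanol and aromatises, and desilylation would give the bis(4-hydroxy-2-methoxyphenyl) diketone A10.
- In favour: the regiochemistry is fixed by polarity, since the unsubstituted diene terminus attacks the ynone β-carbon, and aromatisation drives the reaction. The reaction type is established and metal-free, so it is more secure mechanistically than step 3. The benzyl ethers on the benzyl rings allow the same neutral final hydrogenolysis as the chosen plan (equal).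
- Against: it constructs two benzene rings that the chosen plan buys ready-made in 9, so there is no structural simplification. A8 is a doubly activated, nucleophile-sensitive bis(ynone) whose α-hydrogens are more acidic than those of 12, which puts the meso configuration at greater risk. A8 also requires the same meso dibenzylsuccinyl core as Alternative 2 plus two alkynylations. A9 is moisture-sensitive. A10 carries methyl ethers ortho to the carbonyls that need an extra chelation-assisted Lewis-acid demethylation.
- Comparison: its step economy is the poorest of the four plans, at ten steps or more.

Key step: step 3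

## Route

Step 1
Reactants: 1 4-(benzyloxy)benzyl chloride; 2 triphenylphosphine
Product: 3 [4-(benzyloxy)benzyl]triphenylphosphonium chloride
Conditions: 2 (1.05 equiv), toluene, reflux; cool, filter the salt
Reagents that add atoms: none
Why: SN2 quaternisation of triphenylphosphine by the activated benzylic chloride; the salt should precipitate from toluene, which drives the reaction and purifies the product.

Step 2
Reactants: 3 [4-(benzyloxy)benzyl]triphenylphosphonium chloride; 4 glyoxal (40% aqueous solution)
Product: 8 (1E,3E)-1,4-bis[4-(benzyloxy)phenyl]buta-1,3-diene, via phosphonium ylide 5 (not isolated), via mono-olefination enal 6 (not isolated), via diene isomer mixture 7 (not isolated)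
Conditions: 3 (2.1 equiv), 4 (1.0 equiv), LiOEt (2.2 equiv, slow addition), EtOH, 20 °C; extract into toluene; I2 (2 mol%), toluene, reflux; cool, filter
Reagents that add atoms: none
Why: Double Wittig olefination: the semistabilised ylide 5, generated by ethoxide in the presence of the aldehyde, should olefinate glyoxal once to the enal 6 and again to the isomer mixture 7. Reversible iodine-atom addition then equilibrates the double bonds to the thermodynamically preferred and least soluble E,E isomer 8, which should crystallise away from triphenylphosphine oxide.

Step 3
Reactants: 8 (1E,3E)-1,4-bis[4-(benzyloxy)phenyl]buta-1,3-diene; 9 4-(benzyloxy)-2-hydroxybenzaldehyde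
Product: 11 1,4-bis[4-(benzyloxy)-2-hydroxyphenyl]-2,3-bis[4-(benzyloxy)benzyl]butane-1,4-dione (meso/racemic mixture), via mono-hydroacylation ketone 10 (not isolated)
Conditions: 9 (3 equiv), RhCl(PPh3)3 (10 mol%), NaOAc (20 mol%), toluene–MeCN 5:1, 80 °C, argon
Reagents that add atoms: none
Why: Proposed new method: the closest known reaction type is the rhodium-catalysed hydroacylation of 1,3-dienes with salicylaldehydes, which is established only for a single addition (the stage of 10); the second addition to the internal styrenyl bond of 10 is the unproven part. Acetate-assisted binding of the phenol of 9 to monovalent rhodium delivers the formyl C–H for oxidative addition, giving a phenoxide-chelated acyl hydride of trivalent rhodium that is slow to decarbonylate. Insertion of the s-cis-bound diene 8 into Rh–H puts hydrogen on a benzylic terminus and leaves an η3-allyl over C2–C3–C4; reductive elimination at C2, the allyl end remote from the aryl group, forms the first acyl–C bond and keeps the C3=C4 styrene conjugated. In the second turnover the ketone oxygen and the C3=C4 bond of 10 can bind the next acyl rhodium hydride as a bidentate ligand, so that hydride goes to benzylic C4 with formation of a five-membered oxa-rhodacycle (Rh–C3–C2–C1=O) and reductive elimination makes the C3–acyl bond; the benzylic rhodium alkyl that would lead to a 1,5-diketone needs a less favourable six-membered chelate. No ring is closed, so no mode of ring closure arises. The two new stereocentres (C2 in the first addition, C3 in the second) form under at most weak substrate control, so 11 is expected as a meso/racemic mixture and the relative configuration is left to step 4. The selectivity the step must deliver is therefore regiochemical only, acyl on the two internal carbons and hydrogen on the two benzylic ones, secured by allyl conjugation in the first addition and by ketone chelation in the second; the excess of 9 is meant to outpace migration of the C3=C4 bond into conjugation with the ketone.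

Step 4
Reactants: 11 1,4-bis[4-(benzyloxy)-2-hydroxyphenyl]-2,3-bis[4-(benzyloxy)benzyl]butane-1,4-dione (meso/racemic mixture)
Product: 12 (2R,3S)-1,4-bis[4-(benzyloxy)-2-hydroxyphenyl]-2,3-bis[4-(benzyloxy)benzyl]butane-1,4-dione (meso)
Conditions: DBU (0.2 equiv), EtOH–toluene 4:1, 70 °C, then slow cooling to 20 °C with seeding, argon; AcOH (0.2 equiv); filter
Reagents that add atoms: none
Why: Base-mediated epimerisation of the two ketone α-stereocentres through the enolate, run as a crystallisation-induced diastereomer transformation. The centrosymmetric meso isomer is expected to be the less soluble one and to leave the equilibrium as it crystallises, so C2 and C3 are set by thermodynamic and lattice control.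

Step 5
Reactants: 12 (2R,3S)-1,4-bis[4-(benzyloxy)-2-hydroxyphenyl]-2,3-bis[4-(benzyloxy)benzyl]butane-1,4-dione (meso)
Product: 13 (2R,3S)-1,4-bis(2,4-dihydroxyphenyl)-2,3-bis(4-hydroxybenzyl)butane-1,4-dione (meso, the target)
Conditions: H2 (1 atm), 10% Pd/C, THF–EtOAc, 20 °C; filter through Celite
Reagents that add atoms: none
Why: Heterogeneous hydrogenolysis of the four benzyl aryl ethers under neutral conditions. The ortho-hydroxy, para-oxygenated aryl ketones are vinylogous acid derivatives and should resist carbonyl reduction, and the absence of acid or base should keep C2 and C3 from epimerising and the 1,4-diketone from closing to a furan.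

## Compound list

1 | 4-(benzyloxy)benzyl chloride | ClCc1ccc(OCc2ccccc2)cc1 | starting material
2 | triphenylphosphine | c1ccc(cc1)P(c1ccccc1)c1ccccc1 | starting material
3 | [4-(benzyloxy)benzyl]triphenylphosphonium chloride | [Cl-].c1ccccc1COc1ccc(C[P+](c2ccccc2)(c2ccccc2)c2ccccc2)cc1 | intermediate
4 | glyoxal (40% aqueous solution) | O=CC=O | starting material
5 | [4-(benzyloxy)benzylidene]triphenylphosphorane (ylide) | c1ccccc1COc1ccc(C=P(c2ccccc2)(c2ccccc2)c2ccccc2)cc1 | intermediate (not isolated)
6 | 3-[4-(benzyloxy)phenyl]prop-2-enal, E/Z mixture | O=CC=Cc1ccc(OCc2ccccc2)cc1 | intermediate (not isolated)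
7 | 1,4-bis[4-(benzyloxy)phenyl]buta-1,3-diene, mixture of E,E, E,Z and Z,Z isomers | c1ccccc1COc1ccc(C=CC=Cc2ccc(OCc3ccccc3)cc2)cc1 | intermediate (not isolated)
8 | (1E,3E)-1,4-bis[4-(benzyloxy)phenyl]buta-1,3-diene | c1ccccc1COc1ccc(/C=C/C=C/c2ccc(OCc3ccccc3)cc2)cc1 | intermediate
9 | 4-(benzyloxy)-2-hydroxybenzaldehyde | O=Cc1ccc(OCc2ccccc2)cc1O | starting material
10 | (3E)-1-[4-(benzyloxy)-2-hydroxyphenyl]-2-[4-(benzyloxy)benzyl]-4-[4-(benzyloxy)phenyl]but-3-en-1-one, racemic | O=C(c1ccc(OCc2ccccc2)cc1O)C(Cc1ccc(OCc2ccccc2)cc1)/C=C/c1ccc(OCc2ccccc2)cc1 | intermediate (not isolated)
11 | 1,4-bis[4-(benzyloxy)-2-hydroxyphenyl]-2,3-bis[4-(benzyloxy)benzyl]butane-1,4-dione, mixture of meso and racemic diastereomers | O=C(c1ccc(OCc2ccccc2)cc1O)C(Cc1ccc(OCc2ccccc2)cc1)C(Cc1ccc(OCc2ccccc2)cc1)C(=O)c1ccc(OCc2ccccc2)cc1O | intermediate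
12 | (2R,3S)-1,4-bis[4-(benzyloxy)-2-hydroxyphenyl]-2,3-bis[4-(benzyloxy)benzyl]butane-1,4-dione (meso) | O=C(c1ccc(OCc2ccccc2)cc1O)[C@@H](Cc1ccc(OCc2ccccc2)cc1)[C@@H](Cc1ccc(OCc2ccccc2)cc1)C(=O)c1ccc(OCc2ccccc2)cc1O | intermediate
13 | (2R,3S)-1,4-bis(2,4-dihydroxyphenyl)-2,3-bis(4-hydroxybenzyl)butane-1,4-dione (meso) | O=C(c1ccc(O)cc1O)[C@@H](Cc1ccc(O)cc1)[C@@H](Cc1ccc(O)cc1)C(=O)c1ccc(O)cc1O | target

## Step count and least certain steps

Total step count: 5 (step 2 is telescoped). Longest linear sequence: 5 steps (1 to 3 to 8 to 11 to 12 to 13).

**Step 3 (key step, proposed new method).**
- What may go wrong: the catalyst may stall after the first addition because the internal, 1,2-disubstituted styrenyl bond of the mono-adduct binds rhodium weakly. In the second turnover, hydride insertion may go toward the benzylic rhodium alkyl and so place the acyl group on the benzylic carbon. The remaining double bond may migrate into conjugation with the ketone, after which the ortho phenol would close onto it by oxa-Michael addition. Decarbonylation of the aldehyde may deactivate the catalyst.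
- Fallback (known chemistry): it sets out from 1 and comes back to the route at 13. The lithium enolate of 1-[2,4-bis(benzyloxy)phenyl]ethanone F1 (purchased) is C-benzylated with 1 (LiN(iPr)2, THF, −78 °C to 20 °C) to give 1-[2,4-bis(benzyloxy)phenyl]-3-[4-(benzyloxy)phenyl]propan-1-one F2. Oxidative homocoupling of the lithium enolate of F2 (LiN(iPr)2, THF, −78 °C; then CuCl2, DMF, −78 °C to 20 °C) forms the C2–C3 bond directly and should give 1,4-bis[2,4-bis(benzyloxy)phenyl]-2,3-bis[4-(benzyloxy)benzyl]butane-1,4-dione F3 as a meso/racemic mixture. Base equilibration with crystallisation, as in step 4 but without free phenols, should give the meso hexabenzyl ether F4, and hydrogenolysis of its six benzyl ethers (H2, 10% Pd/C) gives 13.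

**Step 4.**
- What may go wrong: selective crystallisation of the meso isomer may fail, through co-crystallisation or a less soluble racemate. Enolisation may be slow because deprotonation of the ortho phenols deactivates the ketones. Air oxidation of the enolate is also possible.
- Fallback: it sets out from 11 and comes back at 13. The mixture 11 is hydrogenolysed directly (H2, 10% Pd/C, THF–EtOAc) to 1,4-bis(2,4-dihydroxyphenyl)-2,3-bis(4-hydroxybenzyl)butane-1,4-dione F5 as a meso/racemic mixture. The meso isomer 13 is then separated from the racemate by preparative reversed-phase chromatography, and the racemic fraction is re-equilibrated with a mild amine base and recycled.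

**Step 2.**
- What may go wrong: base-induced disproportionation and oligomerisation of glyoxal may occur before olefination, and the reaction may stall after the first olefination, so that conversion to the diene is incomplete.
- Fallback: it sets out from 1 and comes back at 8 by a stepwise, E-selective route. A Michaelis–Arbuzov reaction of 1 with triethyl phosphite (neat, 150 °C) gives diethyl [4-(benzyloxy)benzyl]phosphonate F6. Separately, 4-(benzyloxy)benzaldehyde F7 (purchased) is homologated with (triphenylphosphoranylidene)acetaldehyde (toluene, 80 °C) to (2E)-3-[4-(benzyloxy)phenyl]prop-2-enal F8. Horner–Wadsworth–Emmons olefination of F8 with the anion of F6 (NaH, THF, 0 °C to 20 °C) should give 8 without an isomerisation step.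

**Step 5.**
- What may go wrong: over-reduction of the benzylic ketone carbonyls, or incomplete cleavage if partly debenzylated material precipitates onto the catalyst.
- Fallback: it sets out from 12 and comes back at 13. The benzyl ethers are cleaved by a Lewis acid instead of by hydrogenolysis, with BCl3 and pentamethylbenzene as cation scavenger (CH2Cl2, −78 °C, methanol quench); the low temperature is meant to avoid furan formation. No new compound is made.

## Further compounds

F1 | step 3 | 1-[2,4-bis(benzyloxy)phenyl]ethanone (purchased) | CC(=O)c1ccc(OCc2ccccc2)cc1OCc1ccccc1
F2 | step 3 | 1-[2,4-bis(benzyloxy)phenyl]-3-[4-(benzyloxy)phenyl]propan-1-one | O=C(CCc1ccc(OCc2ccccc2)cc1)c1ccc(OCc2ccccc2)cc1OCc1ccccc1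
F3 | step 3 | 1,4-bis[2,4-bis(benzyloxy)phenyl]-2,3-bis[4-(benzyloxy)benzyl]butane-1,4-dione, meso/racemic mixture | O=C(c1ccc(OCc2ccccc2)cc1OCc1ccccc1)C(Cc1ccc(OCc2ccccc2)cc1)C(Cc1ccc(OCc2ccccc2)cc1)C(=O)c1ccc(OCc2ccccc2)cc1OCc1ccccc1
F4 | step 3 | (2R,3S)-1,4-bis[2,4-bis(benzyloxy)phenyl]-2,3-bis[4-(benzyloxy)benzyl]butane-1,4-dione (meso) | O=C(c1ccc(OCc2ccccc2)cc1OCc1ccccc1)[C@@H](Cc1ccc(OCc2ccccc2)cc1)[C@@H](Cc1ccc(OCc2ccccc2)cc1)C(=O)c1ccc(OCc2ccccc2)cc1OCc1ccccc1
F5 | step 4 | 1,4-bis(2,4-dihydroxyphenyl)-2,3-bis(4-hydroxybenzyl)butane-1,4-dione, meso/racemic mixture | O=C(c1ccc(O)cc1O)C(Cc1ccc(O)cc1)C(Cc1ccc(O)cc1)C(=O)c1ccc(O)cc1O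
F6 | step 2 | diethyl [4-(benzyloxy)benzyl]phosphonate | CCOP(=O)(OCC)Cc1ccc(OCc2ccccc2)cc1
F7 | step 2 | 4-(benzyloxy)benzaldehyde (purchased) | O=Cc1ccc(OCc2ccccc2)cc1
F8 | step 2 | (2E)-3-[4-(benzyloxy)phenyl]prop-2-enal | O=C/C=C/c1ccc(OCc2ccccc2)cc1
F0 | step 5 | none | none
A1 | alternative 1 | naphthalene-1,8-diol | Oc1cccc2cccc(O)c12
A2 | alternative 1 | naphthalene-1,8-diyl bis[(2E)-3-(4-methoxyphenyl)prop-2-enoate] | COc1ccc(/C=C/C(=O)Oc2cccc3cccc(OC(=O)/C=C/c4ccc(OC)cc4)c23)cc1
A3 | alternative 1 | naphthalene-1,8-diyl cis-3,4-bis(4-methoxyphenyl)cyclobutane-cis-1,2-dicarboxylate, aryl trans to adjacent ester (β-truxinate type) | COc1ccc(cc1)[C@@H]2[C@H](c1ccc(OC)cc1)[C@@H](C(=O)Oc1cccc3cccc(O6)c13)[C@H]2C6=O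
A4 | alternative 1 | (2R,3S)-2,3-bis(4-methoxybenzyl)butanedioic acid (meso) | OC(=O)[C@@H](Cc1ccc(OC)cc1)[C@@H](Cc1ccc(OC)cc1)C(=O)O
A5 | alternative 2 | (2R,3S)-N1,N4-dimethoxy-N1,N4-dimethyl-2,3-bis[4-(methoxymethoxy)benzyl]butanediamide (meso) | CON(C)C(=O)[C@@H](Cc1ccc(OCOC)cc1)[C@@H](Cc1ccc(OCOC)cc1)C(=O)N(C)OC
A6 | alternative 2 | 2,4-bis(methoxymethoxy)phenyllithium | [Li]c1ccc(OCOC)cc1OCOC
A7 | alternative 2 | (2R,3S)-1,4-bis[2,4-bis(methoxymethoxy)phenyl]-2,3-bis[4-(methoxymethoxy)benzyl]butane-1,4-dione (meso) | O=C(c1ccc(OCOC)cc1OCOC)[C@@H](Cc1ccc(OCOC)cc1)[C@@H](Cc1ccc(OCOC)cc1)C(=O)c1ccc(OCOC)cc1OCOC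
A8 | alternative 3 | (4R,5S)-4,5-bis[4-(benzyloxy)benzyl]octa-1,7-diyne-3,6-dione (meso) | C#CC(=O)[C@@H](Cc1ccc(OCc2ccccc2)cc1)[C@@H](Cc1ccc(OCc2ccccc2)cc1)C(=O)C#C
A9 | alternative 3 | 1,1-dimethoxy-3-(trimethylsilyloxy)buta-1,3-diene | COC(OC)=CC(=C)O[Si](C)(C)C
A10 | alternative 3 | (2R,3S)-1,4-bis(4-hydroxy-2-methoxyphenyl)-2,3-bis[4-(benzyloxy)benzyl]butane-1,4-dione (meso) | O=C(c1ccc(O)cc1OC)[C@@H](Cc1ccc(OCc2ccccc2)cc1)[C@@H](Cc1ccc(OCc2ccccc2)cc1)C(=O)c1ccc(O)cc1OC
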